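Numbering used throughout: the side chain is counted from the aryloxy carbon (C1H2, C2H bearing OOH, C3 bearing the exocyclic methylene C10, C4H2, C5 ketone, C6=C7 with two methyls); the vanillate ring is ring A. Compounds are numbered 1–17 as in the compound list.

## Analysis of the target

Compound 17 is an acyclic ten-carbon chain attached through C1 to the phenol oxygen of a methyl vanillate ring (ring A). It has one stereocentre, C2, of S configuration. C2 is allylic to C3=C10, alpha to the O–O bond and beta to the aryl ether oxygen, so no other element in the molecule can relay stereochemistry to it. The sensitive groups are: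
- the secondary hydroperoxide, which is reduced by low-valent metals and phosphines and fragmented by base through loss of the C2 hydrogen;
- the C4 methylene between the ketone and the 1,1-disubstituted alkene, whose deprotonation moves C3=C10 into conjugation;
- the C5–C7 enone, which accepts peroxide anions;
- the methyl ester.

The C2 oxygen and the C5 carbonyl carbon stand in a 1,4 relationship. A free hydroxyl at C2 would close onto C5 and dehydrate to an aromatic furan, and the hydroperoxide itself can equilibrate with a six-membered peroxyhemiketal. The difficulty is therefore the order of events: the O–O bond must be set with defined configuration at a hindered allylic carbon before the ketone and the acidic C4 position exist, and must then survive the unveiling of the ketone. The plan rests on the unsubstituted C1 between the ring A phenol oxygen and the oxygenated C2. This pattern is what a phenol leaves when it opens a monosubstituted oxirane at its CH2 end, and the rest of that unit (C2, C3, C10, C4) is a five-carbon methallyl fragment that an ene reaction can extend while regenerating the exocyclic alkene.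

## Retrosynthetic reasoning

**17 from 16.** The last bond cut is the O–C bond between the peroxide and a ketal carbon, leading back to the mixed perketal 16. The base, fluoride and oxidant needed earlier would all attack a free hydroperoxide, whereas a perketal behaves like an ordinary ketal. The forward step only has to hydrolyse that ketal with weak aqueous acid without moving the C3=C10 alkene.

**16 from 15 and 14.** The C5 carbonyl is taken back to the carbinol 15 and then to its silyl ether 14. The ketone is made the last feature of the skeleton to appear, because once it exists C4 is acidic, the enone accepts peroxide anions and a C2 oxygen can reach C5. Holding C5 as a protected alcohol lets the peroxide be introduced by a basic SN2 reaction. Forward, a buffered desilylation and a neutral oxidation must leave the O–O bond alone; C5 becomes sp2, so its configuration is irrelevant.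

**14 from 10 and 13.** The C2–O bond is cut next. Inversion by a peroxide anion on the sulfonate 10 gives the S peroxide, so 10 and its parent alcohol 9 must be R at C2. A protected hydroperoxide, 13, is used as nucleophile because its anion is a weak base and does not attack the methyl ester irreversibly. Reagent 13 is traced to the symmetrical alkene 11 by ozonolysis in an alcohol solvent.

**9 from 8 and 7.** Alcohol 9 carries a robust silyl ether at C5 and a free hydroxyl at C2, whereas the ene product 7 has the reverse. Two silyl groups of different lability solve this: the C2 triethylsilyl ether of 7 survives silylation of C5 (8) and is then removed selectively. The C5 ether is needed because a free C5 alkoxide would displace the C2 sulfonate and close a tetrahydrofuran.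

**7 from 5 and 6.** The C4–C5 bond is cut between the methallyl unit of 5 and aldehyde 6. In a carbonyl-ene reaction the terminal methylene of 5 becomes C4 and the methyl becomes C10, so the exocyclic alkene is regenerated at C3 and no functional group has to be installed first. The forward step must abstract hydrogen from the methyl and not from C2, and must add to the carbonyl carbon of the enal. The new C5 centre is uncontrolled and is erased later.

**5 from 4, and 4 from 2 and 3.** After removal of the silyl group, the ring A oxygen–C1 bond is cut. Phenol 3 opens the epoxide 2 at its CH2 terminus, which forms the ether and selects the C2 configuration in the same step if a chiral cobalt-salen complex accepts only the R epoxide. This is the key disconnection: it joins the two halves, sets the only stereocentre, and uses 3 as bought.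

**2 from 1.** The racemic vinyl epoxide is traced to the enal 1 by methylene transfer from a sulfur ylide to the carbonyl group. One step suffices, and the racemate is exactly what a kinetic resolution requires.

## Alternatives that were turned down

**Alternative 1:** The C4–C5 and C5–C6 bonds are cut together. Forward, a peroxide-bearing allyl chloride A2, carbon monoxide A4 and the isobutenylstannane A3 would be joined under Pd2(dba)3 with AsPh3 (zerovalent palladium) to give perketal A1, which is the same compound as 16.
- For: it builds the whole skipped dienone in one neutral step and needs no protecting-group exchange at C5. On convergence of the dienone it is stronger than the chosen route.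
- Against: A2 is already a chiral allylic peroxide, so the stereocentre and the O–O bond must be made beforehand by chemistry of the kind used here, plus an allylic chlorination next to a perketal. Zerovalent palladium and a soft arsine ligand can reduce an O–O bond on the carbon next to the pi-allyl unit. Direct allyl–vinyl coupling competes with carbon monoxide insertion, and a palladium hydride can move the new beta,gamma alkene into conjugation.
- Comparison: the chosen route needs about four more steps to reach 16, but it keeps transition metals away from the peroxide and settles the stereochemistry in step 2.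

**Alternative 2:** The C2–O peroxide bond is cut. Forward, the E-enal A6 and the tertiary hydroperoxide A7 (identical with 13) would react under a 9-amino-9-deoxy-epi-cinchona alkaloid salt by iminium activation to give the beta-peroxy aldehyde A5.
- For: it is the only plan that forms the O–O-bearing stereocentre directly in the target configuration, with no inversion at a hindered allylic carbon. On that point it is stronger.
- Against: the enamine formed after peroxide addition can attack the O–O bond and close to an epoxide, which is the usual fate of enals under these conditions. The acid co-catalyst also threatens the ketal carbon of the perketal. A5 holds only C1–C4, so C3 still needs its methylene and the aldehyde carbon C4 must become a CH2 attached to an acyl group. That polarity-reversed C–C bond formation has to be carried out with the peroxide on board and would probably pass through A2.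
- Comparison: step economy is no better, and the risk is moved to a long sequence with the peroxide in place. The chosen route resolves first and adds the peroxide late.

**Alternative 3:** The C2–C3 bond is cut. Forward, the 2-iodoallyl ketone A9 would add to the aryloxyacetaldehyde A10 under CrCl2 (divalent chromium) with catalytic NiCl2 (divalent nickel) and a chiral oxazoline–sulfonamide ligand to give the hydroxy ketone A8.
- For: it assembles the full skeleton, ketone included, in one bond formation and is the most convergent of the four plans.
- Against: A8 has a free C2 hydroxyl 1,4 to the C5 ketone, so lactol formation and dehydration to a furan are open. Its conversion to the hydroperoxide with inversion would have to be done in the presence of the enone and the acidic C4 methylene. A9 is a beta-iodo skipped enone that can lose HI or isomerise, and divalent chromium can reduce the enone.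
- Comparison: the chosen route is longer, but the hydroxyl-to-peroxide exchange is done while C5 is a protected carbinol, which removes all three problems.

Key step: step 2

Assumption 1: the target is taken as the open-chain hydroperoxy ketone as drawn; it may equilibrate in solution with the six-membered peroxyhemiketal formed by addition of the OOH group to C5.

Assumption 2: the (S,S) antipode of the cobalt complex is taken to be matched to the R epoxide, as for simple 2-alkyl oxiranes; if the sense is reversed for this substrate, the (R,R) complex is used and nothing else changes.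

## Route

Step 1
Reactants: 1 methacrolein (2-methylprop-2-enal)
Product: 2 racemic 2-(prop-1-en-2-yl)oxirane
Conditions: Me3S+ I−, NaH, DMSO–diglyme, −5 °C to rt; product distilled from the pot into a cold trap
Reagents that add atoms: trimethylsulfonium iodide, C[S+](C)C.[I-]
Why: Corey–Chaykovsky epoxidation: the unstabilised sulfonium ylide adds to the aldehyde carbon rather than to the enal beta-carbon and the betaine closes to the oxirane with loss of dimethyl sulfide; 1 has no alpha-hydrogen, so enolisation does not compete, and the racemic product is what the resolution needs.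

Step 2
Reactants: 2 racemic 2-(prop-1-en-2-yl)oxirane (2.2 equiv; the R enantiomer reacts); 3 methyl vanillate (methyl 4-hydroxy-3-methoxybenzoate)
Product: 4 methyl 4-{[(2R)-2-hydroxy-3-methylbut-3-en-1-yl]oxy}-3-methoxybenzoate
Conditions: (S,S)-(salen)Co[OC(CF3)3] (trivalent cobalt, 4.4 mol%; salen = dianion of N,N'-bis(3,5-di-tert-butylsalicylidene)cyclohexane-1,2-diamine; made from the divalent complex (salen)Co, (CF3)3COH and air), 3 Å MS, TBME, −15 °C to 4 °C; unreacted epoxide evaporated
Reagents that add atoms: none
Why: The perfluoro-tert-butoxide on trivalent cobalt exchanges with phenol 3 to give a cobalt phenoxide, while a second cobalt centre binds the epoxide oxygen as a Lewis acid. The phenoxide attacks the unsubstituted carbon C1 from the backside (SN2) in this bimetallic arrangement; the C2–O bond is not broken, so the R configuration of the reacting epoxide is carried unchanged into the C2 carbinol of 4. The closest known reaction type is the cobalt-salen kinetic resolution of terminal epoxides with phenols, itself the counterpart of the hydrolytic resolution. No ring is closed and one is opened. The stereocentre is selected, not created: the chiral diamine backbone of the (S,S) complex admits only the R epoxide, and with 2.2 equivalents of racemate the phenol is limiting, so all of 3 should become one enantiomer of the ether. Two selectivities are required, discrimination between the epoxide enantiomers and opening at C1 in preference to the allylic carbon C2 or SN2' attack at the alkene terminus; the catalyst supplies the first, and the SN2 character of the opening at the only unhindered CH2, reinforced by the branched isopropenyl group, supplies the second. The ester para to the hydroxyl lowers the pKa of 3 enough for it to exchange onto cobalt, and the sieves exclude water, which would open the epoxide by the same mechanism. The mismatched S epoxide is volatile and leaves on evaporation.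

Step 3
Reactants: 4 methyl 4-{[(2R)-2-hydroxy-3-methylbut-3-en-1-yl]oxy}-3-methoxybenzoate
Product: 5 methyl 3-methoxy-4-{[(2R)-3-methyl-2-(triethylsilyloxy)but-3-en-1-yl]oxy}benzoate
Conditions: TESCl, imidazole, CH2Cl2, 0 °C to rt
Reagents that add atoms: triethylsilyl chloride (TESCl), CC[Si](CC)(CC)Cl
Why: Standard silylation of a secondary alcohol; the C2–O bond is untouched, so the configuration is retained, and the triethylsilyl group is chosen because it must later be removed in the presence of a tert-butyldimethylsilyl ether.

Step 4
Reactants: 5 methyl 3-methoxy-4-{[(2R)-3-methyl-2-(triethylsilyloxy)but-3-en-1-yl]oxy}benzoate; 6 3-methylbut-2-enal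
Product: 7 methyl 4-{[(2R)-5-hydroxy-7-methyl-3-methylidene-2-(triethylsilyloxy)oct-6-en-1-yl]oxy}-3-methoxybenzoate, as a mixture of C5 epimers
Conditions: 6 (2.5 equiv), Me2AlCl (3.5 equiv), CH2Cl2, −78 °C to −20 °C; aq. KNaC4H4O6 (Rochelle salt)
Reagents that add atoms: none
Why: Lewis-acid-promoted carbonyl-ene reaction of an aldehyde with a 1,1-disubstituted alkene: the terminal methylene of 5 (future C4) bonds to the activated carbonyl carbon of 6 (future C5) while a hydrogen passes from the methyl (future C10), which regenerates the exocyclic alkene at C3. The two beta-methyl groups of 6 block conjugate attack, and the C2 hydrogen should not be abstracted because its carbon is inductively deactivated by the silyloxy group and the hydrogen lies near the alkene plane. Me2AlCl also scavenges protons, which protects the new allylic alkoxide from ionisation; the C5 configuration is uncontrolled and is erased in step 11.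

Step 5
Reactants: 7 methyl 4-{[(2R)-5-hydroxy-7-methyl-3-methylidene-2-(triethylsilyloxy)oct-6-en-1-yl]oxy}-3-methoxybenzoate
Product: 8 methyl 4-{[(2R)-5-(tert-butyldimethylsilyloxy)-7-methyl-3-methylidene-2-(triethylsilyloxy)oct-6-en-1-yl]oxy}-3-methoxybenzoate
Conditions: TBSCl, imidazole, DMF, rt
Reagents that add atoms: tert-butyldimethylsilyl chloride (TBSCl), CC(C)(C)[Si](C)(C)Cl
Why: Standard silylation; the tert-butyldimethylsilyl ether survives the mild acid of step 6 and the basic peroxide alkylation of step 9, and it prevents a C5 alkoxide from displacing the C2 sulfonate to form a tetrahydrofuran.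

Step 6
Reactants: 8 methyl 4-{[(2R)-5-(tert-butyldimethylsilyloxy)-7-methyl-3-methylidene-2-(triethylsilyloxy)oct-6-en-1-yl]oxy}-3-methoxybenzoate
Product: 9 methyl 4-{[(2R)-5-(tert-butyldimethylsilyloxy)-2-hydroxy-7-methyl-3-methylideneoct-6-en-1-yl]oxy}-3-methoxybenzoate
Conditions: PPTS (cat.), MeOH–CH2Cl2, 0 °C
Reagents that add atoms: none
Why: Selective acid-catalysed methanolysis of a silyl ether: the triethylsilyl ether is cleaved far faster than the tert-butyldimethylsilyl ether, and PPTS is too weak an acid to ionise the allylic C5 silyl ether.

Step 7
Reactants: 9 methyl 4-{[(2R)-5-(tert-butyldimethylsilyloxy)-2-hydroxy-7-methyl-3-methylideneoct-6-en-1-yl]oxy}-3-methoxybenzoate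
Product: 10 methyl 4-{[(2R)-5-(tert-butyldimethylsilyloxy)-2-(methanesulfonyloxy)-7-methyl-3-methylideneoct-6-en-1-yl]oxy}-3-methoxybenzoate
Conditions: MsCl, Et3N, CH2Cl2, −20 °C; cold aqueous work-up, used crude
Reagents that add atoms: methanesulfonyl chloride (MsCl), CS(=O)(=O)Cl
Why: Mesylation through the sulfene with retention at C2, since only the O–H bond reacts; the electron-withdrawing aryloxymethyl group and the lack of cation stabilisation at C2 should keep this allylic sulfonate from ionising before it is used.

Step 8
Reactants: 11 2,3-dimethylbut-2-ene
Product: 13 2-methoxyprop-2-yl hydroperoxide (2-hydroperoxy-2-methoxypropane), via acetone O-oxide 12 (not isolated)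
Conditions: O3, CH2Cl2–MeOH, −78 °C; N2 purge; concentrated cold behind a shield
Reagents that add atoms: ozone, [O-][O+]=O; methanol, CO
Why: Ozonolysis in a participating solvent (Criegee mechanism): the primary ozonide of the symmetrical alkene splits into acetone and the carbonyl oxide 12, which methanol traps as the alpha-methoxy hydroperoxide; symmetry of 11 ensures a single product beside acetone.

Step 9
Reactants: 10 methyl 4-{[(2R)-5-(tert-butyldimethylsilyloxy)-2-(methanesulfonyloxy)-7-methyl-3-methylideneoct-6-en-1-yl]oxy}-3-methoxybenzoate; 13 2-methoxyprop-2-yl hydroperoxide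
Product: 14 methyl 4-{[(2S)-5-(tert-butyldimethylsilyloxy)-2-[(2-methoxypropan-2-yl)peroxy]-7-methyl-3-methylideneoct-6-en-1-yl]oxy}-3-methoxybenzoate
Conditions: 13 (3 equiv), CsOH·H2O (2.5 equiv), DMF, 0 °C; then 10, 0 °C to rt
Reagents that add atoms: none
Why: SN2 alkylation of a peroxide anion by a secondary allylic sulfonate, which inverts C2 from R to S; the anion is a strong nucleophile but a weak base, which disfavours elimination toward C1, and the allylic position accelerates the substitution. The ester is safe because the peroxide anion is a weaker base than methoxide and no free hydroxide remains with 13 in excess; no ketone is present, so neither enolisation nor conjugate addition can occur.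

Step 10
Reactants: 14 methyl 4-{[(2S)-5-(tert-butyldimethylsilyloxy)-2-[(2-methoxypropan-2-yl)peroxy]-7-methyl-3-methylideneoct-6-en-1-yl]oxy}-3-methoxybenzoate
Product: 15 methyl 4-{[(2S)-5-hydroxy-2-[(2-methoxypropan-2-yl)peroxy]-7-methyl-3-methylideneoct-6-en-1-yl]oxy}-3-methoxybenzoate, as a mixture of C5 epimers
Conditions: TBAF, AcOH (1:1), THF, 0 °C to rt
Reagents that add atoms: none
Why: Fluoride cleavage of the Si–O bond; the acetic acid buffer suppresses base-induced Kornblum–DeLaMare fragmentation at the C2 hydrogen, and acetic acid in THF without added water is too weak to open the perketal.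

Step 11
Reactants: 15 methyl 4-{[(2S)-5-hydroxy-2-[(2-methoxypropan-2-yl)peroxy]-7-methyl-3-methylideneoct-6-en-1-yl]oxy}-3-methoxybenzoate
Product: 16 methyl 3-methoxy-4-{[(2S)-2-[(2-methoxypropan-2-yl)peroxy]-7-methyl-3-methylidene-5-oxooct-6-en-1-yl]oxy}benzoate
Conditions: DMP, NaHCO3, CH2Cl2, 0 °C
Reagents that add atoms: none
Why: Dess–Martin oxidation of a secondary allylic alcohol under bicarbonate buffer: the reagent is neutral and metal-free, does not attack dialkyl peroxides, and gives beta,gamma-unsaturated ketones without moving the double bond; both C5 epimers converge on one ketone.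

Step 12
Reactants: 16 methyl 3-methoxy-4-{[(2S)-2-[(2-methoxypropan-2-yl)peroxy]-7-methyl-3-methylidene-5-oxooct-6-en-1-yl]oxy}benzoate
Product: 17 methyl 4-{[(2S)-2-hydroperoxy-7-methyl-3-methylidene-5-oxooct-6-en-1-yl]oxy}-3-methoxybenzoate (target)
Conditions: AcOH–THF–H2O, 0 °C to rt; cold neutral work-up
Reagents that add atoms: none
Why: Acid hydrolysis of a mixed perketal: protonation and cleavage occur at the ketal carbon, so the C2–O and O–O bonds and the C2 configuration are untouched; acetic acid is too weak to enolise the ketone at a useful rate or to trigger cleavage of the hydroperoxide.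

## Compound list

1 | methacrolein (2-methylprop-2-enal) | C=C(C)C=O | starting material
2 | 2-(prop-1-en-2-yl)oxirane, racemic (the R enantiomer, C=C(C)[C@@H]1CO1, is consumed in step 2) | C=C(C)C1CO1 | intermediate
3 | methyl vanillate (methyl 4-hydroxy-3-methoxybenzoate) | COC(=O)c1ccc(O)c(OC)c1 | starting material
4 | methyl 4-{[(2R)-2-hydroxy-3-methylbut-3-en-1-yl]oxy}-3-methoxybenzoate | C=C(C)[C@H](COc1ccc(C(=O)OC)cc1OC)O | intermediate
5 | methyl 3-methoxy-4-{[(2R)-3-methyl-2-(triethylsilyloxy)but-3-en-1-yl]oxy}benzoate | C=C(C)[C@H](COc1ccc(C(=O)OC)cc1OC)O[Si](CC)(CC)CC | intermediate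
6 | 3-methylbut-2-enal | CC(C)=CC=O | starting material
7 | methyl 4-{[(2R)-5-hydroxy-7-methyl-3-methylidene-2-(triethylsilyloxy)oct-6-en-1-yl]oxy}-3-methoxybenzoate, C5 epimers | C=C(CC(O)C=C(C)C)[C@H](COc1ccc(C(=O)OC)cc1OC)O[Si](CC)(CC)CC | intermediate
8 | methyl 4-{[(2R)-5-(tert-butyldimethylsilyloxy)-7-methyl-3-methylidene-2-(triethylsilyloxy)oct-6-en-1-yl]oxy}-3-methoxybenzoate, C5 epimers | C=C(CC(O[Si](C)(C)C(C)(C)C)C=C(C)C)[C@H](COc1ccc(C(=O)OC)cc1OC)O[Si](CC)(CC)CC | intermediate
9 | methyl 4-{[(2R)-5-(tert-butyldimethylsilyloxy)-2-hydroxy-7-methyl-3-methylideneoct-6-en-1-yl]oxy}-3-methoxybenzoate, C5 epimers | C=C(CC(O[Si](C)(C)C(C)(C)C)C=C(C)C)[C@H](COc1ccc(C(=O)OC)cc1OC)O | intermediate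
10 | methyl 4-{[(2R)-5-(tert-butyldimethylsilyloxy)-2-(methanesulfonyloxy)-7-methyl-3-methylideneoct-6-en-1-yl]oxy}-3-methoxybenzoate, C5 epimers | C=C(CC(O[Si](C)(C)C(C)(C)C)C=C(C)C)[C@H](COc1ccc(C(=O)OC)cc1OC)OS(C)(=O)=O | intermediate
11 | 2,3-dimethylbut-2-ene | CC(C)=C(C)C | starting material
12 | acetone O-oxide (propan-2-one O-oxide), not isolated | CC(C)=[O+][O-] | intermediate
13 | 2-methoxyprop-2-yl hydroperoxide (2-hydroperoxy-2-methoxypropane) | COC(C)(C)OO | intermediate
14 | methyl 4-{[(2S)-5-(tert-butyldimethylsilyloxy)-2-[(2-methoxypropan-2-yl)peroxy]-7-methyl-3-methylideneoct-6-en-1-yl]oxy}-3-methoxybenzoate, C5 epimers | C=C(CC(O[Si](C)(C)C(C)(C)C)C=C(C)C)[C@@H](COc1ccc(C(=O)OC)cc1OC)OOC(C)(C)OC | intermediate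
15 | methyl 4-{[(2S)-5-hydroxy-2-[(2-methoxypropan-2-yl)peroxy]-7-methyl-3-methylideneoct-6-en-1-yl]oxy}-3-methoxybenzoate, C5 epimers | C=C(CC(O)C=C(C)C)[C@@H](COc1ccc(C(=O)OC)cc1OC)OOC(C)(C)OC | intermediate
16 | methyl 3-methoxy-4-{[(2S)-2-[(2-methoxypropan-2-yl)peroxy]-7-methyl-3-methylidene-5-oxooct-6-en-1-yl]oxy}benzoate | C=C(CC(=O)C=C(C)C)[C@@H](COc1ccc(C(=O)OC)cc1OC)OOC(C)(C)OC | intermediate
17 | methyl 4-{[(2S)-2-hydroperoxy-7-methyl-3-methylidene-5-oxooct-6-en-1-yl]oxy}-3-methoxybenzoate | C=C(CC(=O)C=C(C)C)[C@@H](COc1ccc(C(=O)OC)cc1OC)OO | target

## Step count and least certain steps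

Total step count: 12. Longest linear sequence: 11 steps (steps 1–7 and 9–12, from methacrolein 1); step 8 is a one-step side branch that makes reagent 13.

**Step 2 (key step).** The ortho-methoxy group makes the phenoxide of 3 a hindered and possibly chelating ligand on cobalt. This could slow phenoxide delivery, so that unselective background opening or attack at the allylic carbon lowers the enantiomeric purity of 4. Fallback: resolution and etherification are separated. Starting from 2, a hydrolytic kinetic resolution with (R,R)-(salen)Co(OAc) (trivalent cobalt) and about half an equivalent of water should consume the S epoxide as (S)-3-methylbut-3-ene-1,2-diol F2. Unreacted (R)-2-(prop-1-en-2-yl)oxirane F1 is distilled off and opened by 3 with K2CO3 in DMF in a sealed vessel at about 70 °C. Phenoxide attack at C1 leaves C2 untouched, and the sequence rejoins the route at 4.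

**Step 4.** The alkene of 5 is deactivated by the allylic silyloxy group, and the ester and the two ring A ether oxygens sequester the Lewis acid. The ene reaction may therefore be slower than methyl transfer from aluminium to 6, self-condensation of 6, or hydrogen abstraction at C2, which would destroy the stereocentre. Fallback: the C–C bond is formed by a Barbier allylation. Starting from 5, ene-type allylic chlorination with NCS and catalytic PhSeCl in CH2Cl2 should give methyl 4-{[(2R)-3-(chloromethyl)-2-(triethylsilyloxy)but-3-en-1-yl]oxy}-3-methoxybenzoate F3. Indium metal in DMF with 6 then adds the allyl unit to the aldehyde carbon and rejoins the route at 7.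

**Step 9.** The tertiary peroxide anion meets a secondary carbon flanked by a branched alkene and an aryloxymethyl group. Elimination toward C1 (giving a dienyl aryl ether) or SN2' attack at C10 may compete with direct substitution, and any ionisation would erode the C2 configuration. Fallback: the smaller hydroperoxide anion is used and the protecting group is added afterwards. Starting from 10, concentrated H2O2 with KOH in MeOH at 0 °C, with short contact to spare the ester, should give methyl 4-{[(2S)-5-(tert-butyldimethylsilyloxy)-2-hydroperoxy-7-methyl-3-methylideneoct-6-en-1-yl]oxy}-3-methoxybenzoate F4 with inversion. 2-Methoxypropene with catalytic PPTS in CH2Cl2 converts F4 into 14.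

**Step 12.** Aqueous acid acting on the skipped dienone may move C3=C10 into conjugation, or the freed hydroperoxide may add to C5 and not reopen. Fallback: the acid step is moved to a stage without a ketone and the peroxide is finally released by fluoride. Starting from 15, the same aqueous acetic acid gives methyl 4-{[(2S)-2-hydroperoxy-5-hydroxy-7-methyl-3-methylideneoct-6-en-1-yl]oxy}-3-methoxybenzoate F5. One equivalent of TBSCl with imidazole at −20 °C should silylate the more acidic OOH to give methyl 4-{[(2S)-2-[(tert-butyldimethylsilyl)peroxy]-5-hydroxy-7-methyl-3-methylideneoct-6-en-1-yl]oxy}-3-methoxybenzoate F6. Dess–Martin oxidation gives methyl 4-{[(2S)-2-[(tert-butyldimethylsilyl)peroxy]-7-methyl-3-methylidene-5-oxooct-6-en-1-yl]oxy}-3-methoxybenzoate F7, and TBAF buffered with AcOH releases 17.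

## Further compounds

F1 | step 2 | (R)-2-(prop-1-en-2-yl)oxirane | C=C(C)[C@@H]1CO1
F2 | step 2 | (S)-3-methylbut-3-ene-1,2-diol | C=C(C)[C@@H](CO)O
F3 | step 4 | methyl 4-{[(2R)-3-(chloromethyl)-2-(triethylsilyloxy)but-3-en-1-yl]oxy}-3-methoxybenzoate | C=C(CCl)[C@H](COc1ccc(C(=O)OC)cc1OC)O[Si](CC)(CC)CC
F4 | step 9 | methyl 4-{[(2S)-5-(tert-butyldimethylsilyloxy)-2-hydroperoxy-7-methyl-3-methylideneoct-6-en-1-yl]oxy}-3-methoxybenzoate | C=C(CC(O[Si](C)(C)C(C)(C)C)C=C(C)C)[C@@H](COc1ccc(C(=O)OC)cc1OC)OO
F5 | step 12 | methyl 4-{[(2S)-2-hydroperoxy-5-hydroxy-7-methyl-3-methylideneoct-6-en-1-yl]oxy}-3-methoxybenzoate | C=C(CC(O)C=C(C)C)[C@@H](COc1ccc(C(=O)OC)cc1OC)OO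
F6 | step 12 | methyl 4-{[(2S)-2-[(tert-butyldimethylsilyl)peroxy]-5-hydroxy-7-methyl-3-methylideneoct-6-en-1-yl]oxy}-3-methoxybenzoate | C=C(CC(O)C=C(C)C)[C@@H](COc1ccc(C(=O)OC)cc1OC)OO[Si](C)(C)C(C)(C)C
F7 | step 12 | methyl 4-{[(2S)-2-[(tert-butyldimethylsilyl)peroxy]-7-methyl-3-methylidene-5-oxooct-6-en-1-yl]oxy}-3-methoxybenzoate | C=C(CC(=O)C=C(C)C)[C@@H](COc1ccc(C(=O)OC)cc1OC)OO[Si](C)(C)C(C)(C)C
A1 | alternative 1 | methyl 3-methoxy-4-{[(2S)-2-[(2-methoxypropan-2-yl)peroxy]-7-methyl-3-methylidene-5-oxooct-6-en-1-yl]oxy}benzoate (identical with 16) | C=C(CC(=O)C=C(C)C)[C@@H](COc1ccc(C(=O)OC)cc1OC)OOC(C)(C)OC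
A2 | alternative 1 | methyl 4-{[(2S)-3-(chloromethyl)-2-[(2-methoxypropan-2-yl)peroxy]but-3-en-1-yl]oxy}-3-methoxybenzoate | C=C(CCl)[C@@H](COc1ccc(C(=O)OC)cc1OC)OOC(C)(C)OC
A3 | alternative 1 | tributyl(2-methylprop-1-en-1-yl)stannane | CCCC[Sn](CCCC)(CCCC)C=C(C)C
A4 | alternative 1 | carbon monoxide | [C-]#[O+]
A5 | alternative 2 | methyl 3-methoxy-4-{[(2S)-2-[(2-methoxypropan-2-yl)peroxy]-4-oxobutyl]oxy}benzoate | O=CC[C@@H](COc1ccc(C(=O)OC)cc1OC)OOC(C)(C)OC
A6 | alternative 2 | methyl 3-methoxy-4-{[(2E)-4-oxobut-2-en-1-yl]oxy}benzoate | O=C/C=C/COc1ccc(C(=O)OC)cc1OC
A7 | alternative 2 | 2-methoxyprop-2-yl hydroperoxide (identical with 13) | COC(C)(C)OO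
A8 | alternative 3 | methyl 4-{[(2R)-2-hydroxy-7-methyl-3-methylidene-5-oxooct-6-en-1-yl]oxy}-3-methoxybenzoate | C=C(CC(=O)C=C(C)C)[C@H](COc1ccc(C(=O)OC)cc1OC)O
A9 | alternative 3 | 5-iodo-2-methylhexa-2,5-dien-4-one | C=C(I)CC(=O)C=C(C)C
A10 | alternative 3 | methyl 3-methoxy-4-(2-oxoethoxy)benzoate | O=CCOc1ccc(C(=O)OC)cc1OC
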